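The route rests on disconnecting the bond between the carbinol carbon C3 of the chromanone (ring C) and C1' of ring B. Ring B carries 5'-OH para to 2'-OMe, the signature of a p-quinone monoketal (C5' carbonyl, C2' dimethyl ketal), while C3–OH/C4=O is an α-ketol that forms a chelated zinc enediolate. In one operation a chiral dinuclear zinc catalyst adds C3 of racemic 3-hydroxy-5,7-bis(methoxymethoxy)chroman-4-one to C1' of the prenylated quinone monoketal; loss of methanol re-aromatises ring B, giving the aryl–C3 bond, the tertiary alcohol stereocentre and the free 5'-phenol without any ring-B protecting group. Acidic MOM removal then ends the synthesis.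

Key step: step 7

Remark: O-bound salts formed by simple deprotonation (phenoxides, enolates, the catalyst-bound zinc enediolate) are treated as forms of the numbered parent compound and get no number; the sense of induction in step 7 is assigned by analogy with acyclic 2-hydroxy-2'-alkoxyaryl ketones, and the (R,R)-ligand would be used should it prove opposite.

Step 1
Reactants: 1 phloroglucinol; 2 3-chloropropanoic acid
Product: 4 5,7-dihydroxychroman-4-one, via chloroketone 3 (not isolated)
Conditions: TfOH, 80 °C; crude into 2 M aq NaOH, 0 °C→rt; then aq HCl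
Reagents that add atoms: none
Why: Friedel–Crafts acylation of the symmetric, highly activated arene followed by intramolecular Williamson O-alkylation (6-exo-tet) of the ortho phenoxide should close ring C.

Step 2
Reactants: 4 5,7-dihydroxychroman-4-one
Product: 5 5,7-bis(methoxymethoxy)chroman-4-one
Conditions: NaH (2.3 equiv), MOMCl (2.5 equiv), DMF, 0 °C→rt
Reagents that add atoms: chloromethyl methyl ether, COCCl
Why: Williamson etherification of both sodium phenoxides (the chelated 5-OH needs the salt) should proceed because the phenols are deprotonated far ahead of the ketone α-CH2.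

Step 3
Reactants: 5 5,7-bis(methoxymethoxy)chroman-4-one
Product: 6 racemic 3-hydroxy-5,7-bis(methoxymethoxy)chroman-4-one
Conditions: KHMDS (1.1 equiv), THF, −78 °C; then 2-(phenylsulfonyl)-3-phenyloxaziridine, −78 °C; aq NH4Cl
Reagents that add atoms: 2-(phenylsulfonyl)-3-phenyloxaziridine, O=S(=O)(N1OC1c1ccccc1)c1ccccc1
Why: Enolate hydroxylation by oxygen transfer from the N-sulfonyloxaziridine to C3 of the potassium enolate should give the α-ketol, and a racemate suffices because this centre is erased at the enediolate stage of step 7.

Step 4
Reactants: 7 1-bromo-2,4-dimethoxybenzene; 8 prenyl bromide (1-bromo-3-methylbut-2-ene)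
Product: 10 1-bromo-2,4-dimethoxy-3-(3-methylbut-2-en-1-yl)benzene, via aryllithium 9 (not isolated)
Conditions: LDA (1.1 equiv), THF, −78 °C; then 8, −78 °C→rt
Reagents that add atoms: none
Why: Directed ortho-metalation should occur at the C–H flanked by both methoxy groups (bromine is meta to it, so no aryne can form), and SN2 alkylation of the aryllithium with the allylic bromide follows.

Step 5
Reactants: 10 1-bromo-2,4-dimethoxy-3-(3-methylbut-2-en-1-yl)benzene
Product: 13 2,4-dimethoxy-3-(3-methylbut-2-en-1-yl)phenol, via aryllithium 11 (not isolated), via boronate 12 (not isolated)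
Conditions: n-BuLi (1.05 equiv), THF, −78 °C; B(OMe)3, −78 °C→rt; then 30% H2O2, aq NaOH, 0 °C
Reagents that add atoms: trimethyl borate, COB(OC)OC (its atoms stay in intermediate 12 only); hydrogen peroxide, OO
Why: Halogen–lithium exchange, borate trapping and oxidative 1,2-migration of aryl from boron to oxygen should give the phenol, since nucleophilic alkaline hydroperoxide does not epoxidise the isolated trisubstituted alkene.

Step 6
Reactants: 13 2,4-dimethoxy-3-(3-methylbut-2-en-1-yl)phenol
Product: 14 2,4,4-trimethoxy-3-(3-methylbut-2-en-1-yl)cyclohexa-2,5-dien-1-one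
Conditions: PhI(OAc)2 (1.1 equiv), MeOH, 0 °C; NaHCO3 work-up
Reagents that add atoms: methanol, CO
Why: Hypervalent-iodine oxidative dearomatisation of a p-methoxyphenol should trap the phenoxenium-type intermediate with methanol at the para, methoxy-bearing carbon to give the p-quinone monoketal.

Step 7
Reactants: 6 racemic 3-hydroxy-5,7-bis(methoxymethoxy)chroman-4-one; 14 2,4,4-trimethoxy-3-(3-methylbut-2-en-1-yl)cyclohexa-2,5-dien-1-one
Product: 16 (3S)-3-hydroxy-3-[5-hydroxy-2,4-dimethoxy-3-(3-methylbut-2-en-1-yl)phenyl]-5,7-bis(methoxymethoxy)chroman-4-one, via Michael adduct 15 (not isolated)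
Conditions: (S,S)-linked-BINOL (10 mol%), Et2Zn (40 mol%), MS 3Å, THF, −20 °C→rt, Ar (degassed); then PPTS (cat.), CH2Cl2, rt→40 °C
Reagents that add atoms: none
Why: Proposed new method: the zinc catalyst should deprotonate α-ketol 6 to a planar (Z)-zinc enediolate chelated through O3 and O4 (peri 5-OMOM oxygen as third donor), whose C3 adds in a Michael fashion to C5 of dienone 14 (the unsubstituted β-carbon, the future C1'); protonation gives 15, and PPTS then ionises the vinylogous ketal so that methanol is lost and the ring tautomerises to the phenol. The closest known reaction types are the direct Et2Zn/linked-BINOL Michael addition of 2-hydroxy-2'-alkoxyaryl ketones to enones (including formation of tetrasubstituted carbinols) and the enolate Michael addition/aromatisation on quinone monoketals used as formal α-arylation; their combination on a cyclic α-ketol and a quinone monoketal is untested. No ring is closed. The C3 stereocentre is set under catalyst control: both enantiomers of 6 converge on the same achiral enediolate, one face of which the ligand shields, and the (S,S)-ligand is expected to give 3S. The step needs 1,4- over 1,2-addition and attack at C5 rather than C3 of 14, which the prenyl group on C3 and the deactivating methoxy group on C2 should secure; β-elimination of the ring aryloxide and autoxidation of the enediolate are to be held back by the covalent Zn–O bonding, low temperature and exclusion of oxygen.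

Step 8
Reactants: 16 (3S)-3-hydroxy-3-[5-hydroxy-2,4-dimethoxy-3-(3-methylbut-2-en-1-yl)phenyl]-5,7-bis(methoxymethoxy)chroman-4-one
Product: 17 sophonorol D
Conditions: 3 M HCl, MeOH–THF, 40 °C
Reagents that add atoms: none
Why: Acid-catalysed acetal exchange should remove both MOM ethers as dimethoxymethane, while the non-enolisable tertiary α-ketol keeps its configuration and the prenyl group, flanked by two methoxy groups, has no free ortho-phenol to cyclise onto.

Compound list
1 | phloroglucinol (benzene-1,3,5-triol) | Oc1cc(O)cc(O)c1 | starting material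
2 | 3-chloropropanoic acid | OC(=O)CCCl | starting material
3 | 3-chloro-1-(2,4,6-trihydroxyphenyl)propan-1-one | O=C(CCCl)c1c(O)cc(O)cc1O | intermediate
4 | 5,7-dihydroxychroman-4-one | O=C1CCOc2cc(O)cc(O)c12 | intermediate
5 | 5,7-bis(methoxymethoxy)chroman-4-one | O=C1CCOc2cc(OCOC)cc(OCOC)c12 | intermediate
6 | racemic 3-hydroxy-5,7-bis(methoxymethoxy)chroman-4-one | O=C1C(O)COc2cc(OCOC)cc(OCOC)c12 | intermediate
7 | 1-bromo-2,4-dimethoxybenzene | COc1ccc(Br)c(OC)c1 | starting material
8 | prenyl bromide (1-bromo-3-methylbut-2-ene) | CC(C)=CCBr | starting material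
9 | (3-bromo-2,6-dimethoxyphenyl)lithium | [Li]c1c(OC)ccc(Br)c1OC | intermediate
10 | 1-bromo-2,4-dimethoxy-3-(3-methylbut-2-en-1-yl)benzene | COc1ccc(Br)c(OC)c1CC=C(C)C | intermediate
11 | [2,4-dimethoxy-3-(3-methylbut-2-en-1-yl)phenyl]lithium | [Li]c1ccc(OC)c(CC=C(C)C)c1OC | intermediate
12 | dimethyl [2,4-dimethoxy-3-(3-methylbut-2-en-1-yl)phenyl]boronate | COB(OC)c1ccc(OC)c(CC=C(C)C)c1OC | intermediate
13 | 2,4-dimethoxy-3-(3-methylbut-2-en-1-yl)phenol | Oc1ccc(OC)c(CC=C(C)C)c1OC | intermediate
14 | 2,4,4-trimethoxy-3-(3-methylbut-2-en-1-yl)cyclohexa-2,5-dien-1-one (p-quinone monoketal) | O=C1C=CC(OC)(OC)C(CC=C(C)C)=C1OC | intermediate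
15 | (3S)-3-hydroxy-5,7-bis(methoxymethoxy)-3-[2,2,4-trimethoxy-3-(3-methylbut-2-en-1-yl)-5-oxocyclohex-3-en-1-yl]chroman-4-one (Michael adduct, mixture of epimers at the cyclohexenyl C1) | O=C1CC([C@]2(O)COc3cc(OCOC)cc(OCOC)c3C2=O)C(OC)(OC)C(CC=C(C)C)=C1OC | intermediate
16 | (3S)-3-hydroxy-3-[5-hydroxy-2,4-dimethoxy-3-(3-methylbut-2-en-1-yl)phenyl]-5,7-bis(methoxymethoxy)chroman-4-one | COc1c(O)cc([C@]2(O)COc3cc(OCOC)cc(OCOC)c3C2=O)c(OC)c1CC=C(C)C | intermediate
17 | sophonorol D, (3S)-3,5,7-trihydroxy-3-[5-hydroxy-2,4-dimethoxy-3-(3-methylbut-2-en-1-yl)phenyl]chroman-4-one | COc1c(O)cc([C@]2(O)COc3cc(O)cc(O)c3C2=O)c(OC)c1CC=C(C)C | target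

Total step count: 8. Longest linear sequence: 5 steps (1→2→3→7→8 or 4→5→6→7→8).

Steps most likely to fail

1. Step 7 (Proposed new method). Carbon–carbon bond formation between the fully substituted enediolate carbon and the β-carbon next to the ketal may be too slow. That would let β-elimination of the ring aryloxide or autoxidation of the enediolate take over, or the catalyst may discriminate the enediolate faces poorly. The fallback sets out from 6 (with 14) and comes back at 16. Compound 6 would be converted with LiHMDS (2.1 equiv, THF, −78 °C) into its dilithium enediolate, a stoichiometric and more nucleophilic donor that needs no catalyst turnover. Conjugate addition to 14 (the known enolate/quinone-monoketal Michael addition) would give the racemic Michael adduct F1, which PPTS would aromatise to the racemic coupled product F2. Preparative chromatography on a chiral stationary phase (SFC, polysaccharide column) would then deliver the (3S)-enantiomer, which is 16.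

2. Step 4. Metalation may occur at the wrong site (ortho to bromine with aryne formation, or bromine migration by halogen dance), or deprotonation by LDA may be incomplete. The fallback sets out from 7 and comes back at 13, bypassing 10. Halogen–lithium exchange on 7 (n-BuLi, THF, −78 °C), B(OMe)3 and alkaline H2O2 would give 2,4-dimethoxyphenol F3. TIPSCl/imidazole (DMF) would give (2,4-dimethoxyphenoxy)triisopropylsilane F4. n-BuLi (THF, 0 °C) should then metalate only the position between the two methoxy groups, since the bulky, weakly directing silyl ether shields its own ortho position and no bromine is left to misdirect. Prenyl bromide 8 would give the prenylated silyl ether F5, and TBAF (THF, 0 °C) would release 13.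

3. Step 3. The enolate may add to the sulfonimine formed during oxygen transfer, the α-ketol may be over-oxidised under the basic conditions, or the enolate may open ring C by β-elimination. The fallback sets out from 5 and comes back at 6. Soft enolisation (TMSOTf, Et3N, CH2Cl2, 0 °C) would give the silyl enol ether F6. Epoxidation under neutral conditions with dimethyldioxirane (acetone, −40→0 °C; Rubottom oxidation) would give, after 1,4-silyl shift, the 3-(trimethylsilyloxy) ketone F7. Buffered fluoride (TBAF/AcOH, THF, 0 °C) would then give 6 without exposing the α-ketol to strong base.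

Further compounds
F1 | step 7 | racemic 3-hydroxy-5,7-bis(methoxymethoxy)-3-[2,2,4-trimethoxy-3-(3-methylbut-2-en-1-yl)-5-oxocyclohex-3-en-1-yl]chroman-4-one | O=C1CC(C2(O)COc3cc(OCOC)cc(OCOC)c3C2=O)C(OC)(OC)C(CC=C(C)C)=C1OC
F2 | step 7 | racemic 3-hydroxy-3-[5-hydroxy-2,4-dimethoxy-3-(3-methylbut-2-en-1-yl)phenyl]-5,7-bis(methoxymethoxy)chroman-4-one | COc1c(O)cc(C2(O)COc3cc(OCOC)cc(OCOC)c3C2=O)c(OC)c1CC=C(C)C
F3 | step 4 | 2,4-dimethoxyphenol | COc1ccc(O)c(OC)c1
F4 | step 4 | (2,4-dimethoxyphenoxy)tri(propan-2-yl)silane | COc1ccc(O[Si](C(C)C)(C(C)C)C(C)C)c(OC)c1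
F5 | step 4 | [2,4-dimethoxy-3-(3-methylbut-2-en-1-yl)phenoxy]tri(propan-2-yl)silane | COc1ccc(O[Si](C(C)C)(C(C)C)C(C)C)c(OC)c1CC=C(C)C
F6 | step 3 | {[5,7-bis(methoxymethoxy)-2H-chromen-4-yl]oxy}trimethylsilane | COCOc1cc(OCOC)c2C(O[Si](C)(C)C)=CCOc2c1
F7 | step 3 | 5,7-bis(methoxymethoxy)-3-(trimethylsilyloxy)chroman-4-one | COCOc1cc(OCOC)c2C(=O)C(O[Si](C)(C)C)COc2c1
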